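The numbers in the tables were computed for an exercise; noise was put on by code.

Two excesses and a verdict between two flasks are asked.

| setting | Thursday's | Wednesday's | green | amber |
|---|---|---|---|---|
| left-handed substrate | 0.020 M | 0.020 M | 0.020 M | 0.020 M |
| right-handed substrate | 0.020 M | 0.020 M | 0.020 M | 0.020 M |
| partner | 2 equiv | 6 equiv | 3.00 equiv | 3.00 equiv |
| precatalyst | 0.39 mol% | 0.39 mol% | 0.39 mol% | 1.2 mol% |
| remark | run made earlier | run made earlier |  |  |
| time |  |  | 25 h | 25 h |

- Thursday's (time / h: left-handed product / %, right-handed product / %, left-handed substrate / %): 0.250: 0.2, 0.1, 49.8; 0.833: 0.4, 0, 49.6; 1.33: 0.2, 0, 50.2; 2.00: 0.5, 0.2, 48.8; 3.00: 1.0, 0.1, 49.2; 4.00: 1.1, 0.2, 48.5; 5.00: 2.1, 0.8, 48.2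
- Wednesday's (time / h: left-handed product / %, right-handed product / %, left-handed substrate / %): 0.250: 0.2, 0, 50.2; 0.833: 0.2, 0, 49.5; 1.33: 1.0, 0, 49.2; 2.00: 2.3, 0.3, 47.5; 3.00: 4.8, 0.8, 45.7; 4.00: 7.5, 1.2, 42.8; 5.00: 9.4, 1.5, 40.2

(readings scatter by 0.3 percentage points)

- free catalyst is single-handed; left-handed substrate and right-handed substrate are mirror images of each other, charged as a racemate, each of them at the stated concentration
- an excess is below zero if the other one leads
- no earlier run changes the charge of precatalyst; that part of a forecast is a guess

- the winner by excess of left-handed product over right-handed product in the product; "neither" if no more than 2 percentage points parts them (green / amber / neither)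
- excess of left-handed product over right-handed product in the product at the end, green
- excess of left-handed product over right-handed product in the product at the end, amber

The bench rule says the excess in the product stays at its early value. Wednesday's last reading gives 72.5%, so this rule makes green and amber equal.

But I work with the fraction left. I assume both substrates meet the same catalyst and partner, like two absorbers in one beam. Each then decays under one shared exposure E: the left-handed fraction left is exp(-E), the right-handed exp(-E/s). Here s, the selectivity factor, is the ratio of the logarithms of the two fractions left. The catalyst's history sits in E and cancels in s.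

Right-handed substrate isn't read, so I count both fractions from the products. In Wednesday's flask at 5.00 h they are 0.812 and 0.970, so s reads 6.84. That reading is soft, since the right-handed product's 1.5% carries a scatter of 0.3 percentage points.

The momentary product ratio is s times the ratio of the fractions left, so the bench rule ends as that ratio leaves one. Wednesday's flask already stands at 0.837.

For E, Wednesday's flask gains 0.0537 h⁻¹ between 3.00 h and 5.00 h. I scale this first order in partner and in loading, the loading being a guess, and ignore any lag. Green gets E = 0.671 and amber 2.06. Green's ratio of fractions left is then 0.564, further from one than Wednesday's. My excesses are 67.9% for green and 54.0% for amber.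

The forecast says green, with 66% and 54%: “Higher conversion still erodes the excess, so green should win.” My green figure stands above its figure.

The flask gives green, with 66.5% for green and 52.8% for amber.

    free catalyst + left-handed substrate ⇌ catalyst intermediate A (K = 70.0 M⁻¹, k = 11.0 M⁻¹ s⁻¹)
    free catalyst + right-handed substrate ⇌ catalyst intermediate B (K = 22.0 M⁻¹, k = 20.0 M⁻¹ s⁻¹)
    partner + catalyst intermediate A → free catalyst + left-handed product (k = 0.110 M⁻¹ s⁻¹)
    partner + catalyst intermediate B → free catalyst + right-handed product (k = 0.0530 M⁻¹ s⁻¹)
    partner + precatalyst → free catalyst + spent reagent (k = 8.70 × 10⁻⁴ M⁻¹ s⁻¹)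
    partner + free catalyst → spent catalyst (k = 4.70 × 10⁻⁴ M⁻¹ s⁻¹)

For the forecast's green figure to fail, a run would have to sit as far from green as the nearest settings above it that move the excess by 5 points, which are 0.68 mol% of precatalyst or 6.06 equiv of partner, each moved with the other charges and the time held. In amber, 14% of the left-handed substrate is left, and s turns that into an excess of 55.0%. The neighbouring flask is amber with 3 mol% of precatalyst, and 0.80% of its left-handed substrate is left at 25.0 h. So s puts its right-handed fraction left at 0.494, against the simulated 47%, and its excess at 32.4%. That flask shows 30.4%.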